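**Plan**

- Retrosynthetic cuts: the two C8–N bonds of the guanine imidazole (to a salicylaldehyde and 2,5,6-triaminopyrimidin-4(3H)-one); the formyl C–C bond on ring A; the diaryl-ether bond O–C2 of ring A, which opens the 14-membered ring once ring A is taken back to a cyclohexanone; the piperazine C–N bonds, via a diketopiperazine, to the two amide bonds of an O-methyl-Tyr/Tyr dipeptide.
- Enabling feature: in ring A (the phenol ring carrying OH, ether O, CH2 arm and guanine) the ether-bearing carbon C2 is ortho to the hydroxyl-bearing carbon C1. With C1 as a ketone carbonyl, C2 is an α-carbon that, as its bromide, accepts the ring-B phenoxide oxygen by SN2.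
- Forward order: dipeptide, diketopiperazine ring, piperazine, Birch dearomatisation of the anisole ring to the cyclohexanone, α-bromination, 14-membered ring by O-alkylation, re-aromatisation of ring A, formylation, imidazole ring of the guanine, Boc removal.
- Stereochemistry: both piperazine centres (S,S) come from the two L-amino acids and are not touched after amide reduction. The sp3 centres of dearomatised ring A are transient and disappear on aromatisation.

Key step: step 8

Remark: ring A is numbered C1 (C=O, later C–OH), C2 (C–Br, later C–OAr), C4 (CH2 arm), C6 (later guanine); ring B is the p-phenylene ring from tyrosine. Salts, conjugate bases and borane adducts of a numbered compound are treated as forms of that compound. Ring-A sp3 centres in 11–14 arise as mixtures and are written without descriptors. Compounds 1, 2 and 18 are taken as catalogue materials.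

**Route**

Step 1
Reactants: 1 N-Boc-O-methyl-L-tyrosine; 2 L-tyrosine methyl ester
Product: 3 Boc-L-Tyr(Me)-L-Tyr-OMe
Conditions: EDC·HCl, HOBt, CH2Cl2/DMF, 0 °C → rt
Reagents that add atoms: none
Why: Carbodiimide/HOBt amide coupling of a urethane-protected acid should proceed without epimerisation, the amine being far more nucleophilic than the free phenol.

Step 2
Reactants: 3 Boc-L-Tyr(Me)-L-Tyr-OMe
Product: 5 cyclo(L-Tyr(Me)-L-Tyr) diketopiperazine, via dipeptide amine 4 (not isolated)
Conditions: HCO2H, rt; then sec-BuOH/toluene (4:1), reflux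
Reagents that add atoms: none
Why: Acidolytic Boc removal frees the N-terminal amine, which should close onto the methyl ester on heating (6-exo-trig aminolysis, the classical dipeptide-ester to diketopiperazine cyclisation) with both α-centres retained.

Step 3
Reactants: 5 cyclo(L-Tyr(Me)-L-Tyr) diketopiperazine
Product: 6 (2S,5S)-2-(4-hydroxybenzyl)-5-(4-methoxybenzyl)piperazine
Conditions: BH3·THF, THF, reflux; MeOH, then 6 M HCl, reflux; NaOH
Reagents that add atoms: none
Why: Borane reduction of both secondary lactams to amines should leave the aryl ether and the two stereocentres untouched, and acidic methanolysis breaks the amine–borane adducts.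

Step 4
Reactants: 6 (2S,5S)-2-(4-hydroxybenzyl)-5-(4-methoxybenzyl)piperazine
Product: 7 di-tert-butyl (2S,5S)-2-(4-hydroxybenzyl)-5-(4-methoxybenzyl)piperazine-1,4-dicarboxylate
Conditions: Boc2O (2.2 equiv), Et3N, MeOH, rt
Reagents that add atoms: di-tert-butyl dicarbonate (Boc2O), CC(C)(C)OC(=O)OC(=O)OC(C)(C)C
Why: Carbamate formation at both secondary amines is standard, and without an acylation catalyst the phenol should not be carbonylated.

Step 5
Reactants: 7 di-Boc hydroxybenzyl/methoxybenzyl piperazine
Product: 9 di-tert-butyl (2S,5S)-2-(4-hydroxybenzyl)-5-[(4-oxocyclohex-1-en-1-yl)methyl]piperazine-1,4-dicarboxylate, via methyl dienol ether 8 (not isolated)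
Conditions: Li, NH3(l)/THF/t-BuOH, −78 → −33 °C; NH4Cl; then (CO2H)2, THF/H2O, rt
Reagents that add atoms: water, O
Why: In this Birch reduction the ring-B lithium phenoxide resists electron transfer while the 4-alkylanisole ring gives the 1-methoxy-1,4-diene, and mild oxalic acid hydrolysis of the enol ether should unmask the β,γ-unsaturated ketone without cleaving the Boc groups.

Step 6
Reactants: 9 β,γ-unsaturated ketone
Product: 10 di-tert-butyl (2S,5S)-2-(4-hydroxybenzyl)-5-[(4-oxocyclohexyl)methyl]piperazine-1,4-dicarboxylate
Conditions: H2 (1 atm), 10% Pd/C, EtOAc, rt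
Reagents that add atoms: none
Why: Catalytic hydrogenation of the trisubstituted alkene (any conjugated isomer converges too) gives the 4-substituted cyclohexanone, whose C4 is not a stereocentre, so no selectivity is required.

Step 7
Reactants: 10 cyclohexanone–phenol
Product: 12 di-tert-butyl (2S,5S)-2-[(3-bromo-4-oxocyclohexyl)methyl]-5-(4-hydroxybenzyl)piperazine-1,4-dicarboxylate (mixture of ring-A diastereomers), via bis-trimethylsilyl derivative 11 (not isolated)
Conditions: LiHMDS (2.2 equiv), THF, −78 °C; TMSCl; pentane filtration; then NBS, THF, −78 °C; aq. citric acid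
Reagents that add atoms: N-bromosuccinimide, O=C1CCC(=O)N1Br
Why: Double deprotonation and O-silylation mask the phenol and give the silyl enol ether, which NBS should brominate far faster than the silylated aryl ring (silyl enol ether halogenation); the two α-carbons are constitutionally equivalent, the new C2 and C4 centres are deliberately left uncontrolled, and the aryl silyl ether hydrolyses on the mildly acidic work-up.

Step 8
Reactants: 12 bromo ketone–phenol
Product: 13 macrocyclic 2-aryloxycyclohexanone (ring-B oxygen bonded to ring-A C2; N,N′-di-Boc; piperazine S,S; ring-A C2/C4 epimers)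
Conditions: Cs2CO3 (3 equiv), DMF, 40 °C, 12 added by syringe pump (final 2 mM)
Reagents that add atoms: none
Why: Caesium carbonate converts the ring-B phenol into its phenoxide, whose oxygen attacks ring-A C2 (α to the ketone) from the back side and expels bromide, an intramolecular Williamson etherification of the kind known between phenols and 2-bromocyclohexanone, run here at high dilution. The single ring formed is the 14-membered macrocycle, closed in a 14-exo-tet mode. C2 is set with inversion but is left undefined together with C4, since both become sp2 in step 9; only the C2/C4-cis product (ether oxygen and CH2 arm able to sit 1,3-diaxial on the chair and converge on the piperazine) can bridge, and the bromide epimers should interconvert by enolisation and exchange with liberated bromide so that material funnels through the trans-bromide. The step needs O- over C-alkylation, substitution over dehydrobromination or Favorskii contraction, and cyclisation over oligomerisation. These are secured by the soft carbonate base in a polar aprotic solvent, the carbonyl-accelerated SN2 at the α-carbon, the blocked para position of the phenoxide and slow addition. The (2S,5S) piperazine centres are remote and untouched, and their cis-2,5 relationship places both arms on the same face of the piperazine.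

Step 9
Reactants: 13 macrocyclic 2-aryloxycyclohexanone
Product: 15 macrocyclic phenol (ring A aromatic: C1–OH, C2–OAr, C4–CH2; N,N′-di-Boc; S,S), via macrocyclic enone 14 (not isolated)
Conditions: Pd(TFA)2 (5 mol %), 2-(dimethylamino)pyridine (10 mol %), TsOH (20 mol %), O2 (1 atm), DMSO, 80 °C
Reagents that add atoms: none
Why: Pd(II)-catalysed aerobic dehydrogenation of cyclohexanones to phenols (Pd-enolate formation and β-hydride elimination twice, then tautomerisation, O2 reoxidising Pd(0)) should erase the ring-A stereocentres and build the cyclophane strain under the driving force of aromatisation.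

Step 10
Reactants: 15 macrocyclic phenol
Product: 17 macrocyclic salicylaldehyde (CHO at ring-A C6), via salicyl alcohol 16 (not isolated)
Conditions: MgCl2, Et3N, (CH2O)n, MeCN, reflux
Reagents that add atoms: paraformaldehyde (as formaldehyde), C=O
Why: In this Casnati–Skattebøl ortho-formylation the magnesium phenoxide delivers formaldehyde to C6, the only free ortho position (C2 carries the ether, C4 the arm), and the resulting benzylic alkoxide is oxidised by a second formaldehyde through hydride transfer; ring B has no free hydroxyl and should stay untouched.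

Step 11
Reactants: 17 macrocyclic salicylaldehyde; 18 2,5,6-triaminopyrimidin-4(3H)-one sulfate
Product: 21 N,N′-di-Boc-guanipiperazine A, via Schiff base 19 (not isolated), via 7,8-dihydroguanine 20 (not isolated)
Conditions: NaOAc, DMSO, 60 °C; then O2 (1 atm), 100 °C
Reagents that add atoms: none
Why: The 5-amino group, the most nucleophilic of the three, should condense with the aldehyde, the 6-amino group then adds to the imine carbon, and aerobic dehydrogenation of the resulting aminal gives the imidazole ring (oxidative purine annulation from an aldehyde, analogous to benzimidazole formation from o-diamines).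

Step 12
Reactants: 21 N,N′-di-Boc-guanipiperazine A
Product: 22 guanipiperazine A
Conditions: TFA/CH2Cl2 (1:3), 0 °C → rt; basic ion-exchange resin
Reagents that add atoms: none
Why: Acidolysis of the two tert-butyl carbamates followed by neutralisation should free the piperazine, the diaryl ether, phenol, guanine and both stereocentres being stable to TFA.

**Compound list**

1 | N-Boc-O-methyl-L-tyrosine | CC(C)(C)OC(=O)N[C@@H](Cc1ccc(OC)cc1)C(=O)O | starting material
2 | L-tyrosine methyl ester | COC(=O)[C@@H](N)Cc1ccc(O)cc1 | starting material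
3 | Boc-L-Tyr(Me)-L-Tyr-OMe | CC(C)(C)OC(=O)N[C@@H](Cc1ccc(OC)cc1)C(=O)N[C@@H](Cc1ccc(O)cc1)C(=O)OC | intermediate
4 | H-L-Tyr(Me)-L-Tyr-OMe (dipeptide amine, formate salt in the flask) | N[C@@H](Cc1ccc(OC)cc1)C(=O)N[C@@H](Cc1ccc(O)cc1)C(=O)OC | intermediate (not isolated)
5 | (3S,6S)-3-(4-hydroxybenzyl)-6-(4-methoxybenzyl)piperazine-2,5-dione | O=C1N[C@@H](Cc2ccc(O)cc2)C(=O)N[C@H]1Cc1ccc(OC)cc1 | intermediate
6 | (2S,5S)-2-(4-hydroxybenzyl)-5-(4-methoxybenzyl)piperazine | Oc1ccc(cc1)C[C@H]1CN[C@H](CN1)Cc1ccc(OC)cc1 | intermediate
7 | di-tert-butyl (2S,5S)-2-(4-hydroxybenzyl)-5-(4-methoxybenzyl)piperazine-1,4-dicarboxylate | Oc1ccc(cc1)C[C@H]1CN(C(=O)OC(C)(C)C)[C@H](CN1C(=O)OC(C)(C)C)Cc1ccc(OC)cc1 | intermediate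
8 | di-tert-butyl (2S,5S)-2-(4-hydroxybenzyl)-5-[(4-methoxycyclohexa-1,4-dien-1-yl)methyl]piperazine-1,4-dicarboxylate | Oc1ccc(cc1)C[C@H]1CN(C(=O)OC(C)(C)C)[C@H](CN1C(=O)OC(C)(C)C)CC1=CCC(OC)=CC1 | intermediate (not isolated)
9 | di-tert-butyl (2S,5S)-2-(4-hydroxybenzyl)-5-[(4-oxocyclohex-1-en-1-yl)methyl]piperazine-1,4-dicarboxylate | Oc1ccc(cc1)C[C@H]1CN(C(=O)OC(C)(C)C)[C@H](CN1C(=O)OC(C)(C)C)CC1=CCC(=O)CC1 | intermediate
10 | di-tert-butyl (2S,5S)-2-(4-hydroxybenzyl)-5-[(4-oxocyclohexyl)methyl]piperazine-1,4-dicarboxylate | Oc1ccc(cc1)C[C@H]1CN(C(=O)OC(C)(C)C)[C@H](CN1C(=O)OC(C)(C)C)CC1CCC(=O)CC1 | intermediate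
11 | bis-trimethylsilyl derivative of 10 (aryl O-TMS and ring-A trimethylsilyl enol ether) | C[Si](C)(C)Oc1ccc(cc1)C[C@H]1CN(C(=O)OC(C)(C)C)[C@H](CN1C(=O)OC(C)(C)C)CC1CCC(O[Si](C)(C)C)=CC1 | intermediate (not isolated)
12 | di-tert-butyl (2S,5S)-2-[(3-bromo-4-oxocyclohexyl)methyl]-5-(4-hydroxybenzyl)piperazine-1,4-dicarboxylate, ring-A diastereomers | Oc1ccc(cc1)C[C@H]1CN(C(=O)OC(C)(C)C)[C@H](CN1C(=O)OC(C)(C)C)CC1CCC(=O)C(Br)C1 | intermediate
13 | macrocyclic 2-aryloxycyclohexanone (14-membered ring, N,N′-di-Boc, piperazine S,S, ring-A epimers) | O=C1CCC2CC1Oc1ccc(cc1)C[C@H]1CN(C(=O)OC(C)(C)C)[C@H](CN1C(=O)OC(C)(C)C)C2 | intermediate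
14 | macrocyclic enone (ring A: C1=O, C5=C6, C2–OAr) | O=C1C=CC2CC1Oc1ccc(cc1)C[C@H]1CN(C(=O)OC(C)(C)C)[C@H](CN1C(=O)OC(C)(C)C)C2 | intermediate (not isolated)
15 | macrocyclic phenol (ring A aromatic, OH ortho to the diaryl ether, N,N′-di-Boc, S,S) | Oc1ccc2cc1Oc1ccc(cc1)C[C@H]1CN(C(=O)OC(C)(C)C)[C@H](CN1C(=O)OC(C)(C)C)C2 | intermediate
16 | macrocyclic salicyl alcohol (CH2OH at ring-A C6) | OCc1cc2cc(c1O)Oc1ccc(cc1)C[C@H]1CN(C(=O)OC(C)(C)C)[C@H](CN1C(=O)OC(C)(C)C)C2 | intermediate (not isolated)
17 | macrocyclic salicylaldehyde (CHO at ring-A C6) | O=Cc1cc2cc(c1O)Oc1ccc(cc1)C[C@H]1CN(C(=O)OC(C)(C)C)[C@H](CN1C(=O)OC(C)(C)C)C2 | intermediate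
18 | 2,5,6-triaminopyrimidin-4(3H)-one sulfate | Nc1nc(N)c(N)c(=O)[nH]1.OS(=O)(=O)O | starting material
19 | Schiff base of 17 at the 5-amino group of the triaminopyrimidinone | Nc1nc(N)c(N=Cc2cc3cc(c2O)Oc2ccc(cc2)C[C@H]2CN(C(=O)OC(C)(C)C)[C@H](CN2C(=O)OC(C)(C)C)C3)c(=O)[nH]1 | intermediate (not isolated)
20 | 8-aryl-7,8-dihydroguanine (cyclised aminal, C8 epimers) | Nc1nc2c(c(=O)[nH]1)NC(N2)c1cc3cc(c1O)Oc1ccc(cc1)C[C@H]1CN(C(=O)OC(C)(C)C)[C@H](CN1C(=O)OC(C)(C)C)C3 | intermediate (not isolated)
21 | N,N′-di-Boc-guanipiperazine A | Nc1nc2nc(-c3cc4cc(c3O)Oc3ccc(cc3)C[C@H]3CN(C(=O)OC(C)(C)C)[C@H](CN3C(=O)OC(C)(C)C)C4)[nH]c2c(=O)[nH]1 | intermediate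
22 | guanipiperazine A | Nc1nc2nc(-c3cc4cc(c3O)Oc3ccc(cc3)C[C@H]3CN[C@H](CN3)C4)[nH]c2c(=O)[nH]1 | target

**Totals and risks**

Total steps: 12. Longest linear sequence: 12 steps (1 or 2 to 22).

Steps most likely to fail:

1. Step 8 (macrocyclic etherification). Intermolecular etherification to oligomers may outrun ring closure, base may cause dehydrobromination or ring contraction, and one of the two diastereomeric ring-A series may cyclise only slowly. Fallback: the approach changes from halide displacement under base to redox activation of a hydroxyl under neutral conditions. It sets out from ketone 10 through its bis-silyl derivative 11 (made as in step 7). Rubottom oxidation (mCPBA, CH2Cl2, −20 °C; citric acid/MeOH) should give the α-hydroxy ketone F1. A macrocyclic Mitsunobu etherification (PPh3, DIAD, toluene/THF, slow addition, high dilution) then joins the ring-B phenol oxygen to the same ring-A carbon with inversion. The fallback comes back to the route at macrocyclic ketone 13.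

2. Step 9 (aromatisation). The Boc groups may be lost by acidolysis in hot DMSO with sulfonic acid, the oxidation may stall after the first dehydrogenation, and the second dehydrogenation may be slowed by the strain that builds as ring A flattens. Fallback: two stoichiometric, acid-free dehydrogenations at or below room temperature, setting out from 13. Kinetic silylation at the unsubstituted α-methylene (LiHMDS, TMSCl, THF, −78 °C) gives the trimethylsilyl enol ether F2, and Saegusa–Ito oxidation (Pd(OAc)2, MeCN, rt) gives enone 14, now isolated. A second silylation at the aryloxy-bearing α′-carbon gives the cross-conjugated silyl dienol ether F3. A second Saegusa–Ito oxidation gives the 2,5-dienone, which tautomerises, so the fallback comes back to the route at phenol 15.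

3. Step 11 (oxidative guanine annulation). Ring closure of the hydrogen-bonded Schiff base may be incomplete, the electron-rich triaminopyrimidinone and the phenol may be degraded by oxygen at 100 °C, and the imine may hydrolyse back. Fallback: the C8 carbon is brought in at the acid oxidation level so that no oxidant is needed in the ring closure. It sets out from aldehyde 17. Pinnick oxidation (NaClO2, NaH2PO4, 2-methyl-2-butene, t-BuOH/H2O) gives the salicylic acid F4. Carbodiimide coupling (EDC, HOBt, DMF/H2O) with the 5-amino group of 18 gives the 5-acylamino pyrimidinone F5. Base-induced cyclodehydration (2 M NaOH, EtOH, reflux; Traube-type closure, Boc-compatible) comes back to the route at 21.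

**Further compounds**

F1 | step 8 | di-tert-butyl (2S,5S)-2-[(3-hydroxy-4-oxocyclohexyl)methyl]-5-(4-hydroxybenzyl)piperazine-1,4-dicarboxylate (ring-A diastereomers) | Oc1ccc(cc1)C[C@H]1CN(C(=O)OC(C)(C)C)[C@H](CN1C(=O)OC(C)(C)C)CC1CCC(=O)C(O)C1
F2 | step 9 | trimethylsilyl enol ether of 13 (ring A: C1(OTMS)=C6) | C[Si](C)(C)OC1=CCC2CC1Oc1ccc(cc1)C[C@H]1CN(C(=O)OC(C)(C)C)[C@H](CN1C(=O)OC(C)(C)C)C2
F3 | step 9 | trimethylsilyl dienol ether of 14 (ring A: C1(OTMS)=C2(OAr), C5=C6) | C[Si](C)(C)OC1=C2Oc3ccc(cc3)C[C@H]3CN(C(=O)OC(C)(C)C)[C@H](CN3C(=O)OC(C)(C)C)CC(C2)C=C1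
F4 | step 11 | macrocyclic salicylic acid (CO2H at ring-A C6) | OC(=O)c1cc2cc(c1O)Oc1ccc(cc1)C[C@H]1CN(C(=O)OC(C)(C)C)[C@H](CN1C(=O)OC(C)(C)C)C2
F5 | step 11 | N-(2,6-diamino-4-oxo-3,4-dihydropyrimidin-5-yl) amide of F4 | Nc1nc(N)c(NC(=O)c2cc3cc(c2O)Oc2ccc(cc2)C[C@H]2CN(C(=O)OC(C)(C)C)[C@H](CN2C(=O)OC(C)(C)C)C3)c(=O)[nH]1
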